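Everything rests on disconnecting O1U–C2U of upper ring C. C4U bears two 2,3,4-trioxygenated phenyl rings, upper ring A (through C4aU) and lower ring A (through C6L); in the open precursor they are identical and C4U is not stereogenic. The precursor is a cis-epoxide, (2S,3R)-2-(4-benzyloxyphenyl)-3-(diarylmethyl)oxirane, with two identical ortho-phenols. One acid-mediated 6-endo closure forms O1U–C2U with inversion, closes upper ring C and makes C4U stereogenic by selecting one of the two diastereotopic aryl groups. The untouched aryl keeps a lone free phenol (C7L) that steers bromination to C4aL, where the lower flavan-3,4-diol ring is then annulated.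

Key step: step 11

Remark (labels): flavan numbering is used, U for the upper 4-arylflavan-3-ol unit and L for the lower flavan-3,4-diol unit; target = upper (2R,3R,4S), lower (2R,3R,4S), both 2,3-cis-3,4-trans.
Remark (assumption): in step 16 the (R)-diamine is assumed to give the (2S,3S)-anti adduct, the mirror image of the sense associated with the (S)-diamine; if the sense proves opposite, the (S)-diamine is used.

Step 1
Reactants: 1 pyrogallol; 2 2,3,4-trihydroxybenzoic acid
Product: 3 bis(2,3,4-trihydroxyphenyl)methanone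
Conditions: BF3·OEt2 (excess), 85 °C; then aq. NaOAc
Reagents that add atoms: none
Why: Friedel–Crafts (Nencki-type) acylation of pyrogallol occurs at C4, ortho and para to hydroxyls, as in the usual syntheses of polyhydroxybenzophenones, and gives both rings with the same carbonyl-directed pattern of three phenols.

Step 2
Reactants: 3 bis(2,3,4-trihydroxyphenyl)methanone
Product: 4 bis[2,3-dihydroxy-4-(methoxymethoxy)phenyl]methanone
Conditions: MOMCl (2.05 equiv), i-Pr2NEt (2.1 equiv), DMF, −10 °C → rt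
Reagents that add atoms: chloromethyl methyl ether, COCCl
Why: Selective Williamson-type O-alkylation: the two hydroxyls para to the carbonyl are the most acidic and should react with a weak amine base before the 3-hydroxyls and the chelated 2-hydroxyls.

Step 3
Reactants: 4 bis[2,3-dihydroxy-4-(methoxymethoxy)phenyl]methanone
Product: 5 bis[3-(benzyloxy)-2-hydroxy-4-(methoxymethoxy)phenyl]methanone
Conditions: BnBr (2.1 equiv), K2CO3 (2.2 equiv), DMF, rt
Reagents that add atoms: benzyl bromide, BrCc1ccccc1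
Why: Williamson etherification of the free 3-hydroxyls, while the 2-hydroxyls stay locked in hydrogen bonds to the ketone, as in the partial alkylation of gallacetophenone.

Step 4
Reactants: 5 bis[3-(benzyloxy)-2-hydroxy-4-(methoxymethoxy)phenyl]methanone
Product: 6 bis[3-(benzyloxy)-2-hydroxy-4-(methoxymethoxy)phenyl]methanol
Conditions: NaBH4 (excess), EtOH/THF, 0 °C → rt; neutral work-up, used crude
Reagents that add atoms: none
Why: Hydride reduction of a 2-hydroxybenzophenone; no stereocentre arises because the two aryl groups are identical.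

Step 5
Reactants: 6 bis[3-(benzyloxy)-2-hydroxy-4-(methoxymethoxy)phenyl]methanol
Product: 7 bis[3-(benzyloxy)-2-(tert-butyldimethylsilyloxy)-4-(methoxymethoxy)phenyl]methanol
Conditions: TBSCl (2.2 equiv), imidazole, DMF, 0 °C
Reagents that add atoms: tert-butyldimethylsilyl chloride, CC(C)(C)[Si](C)(C)Cl
Why: Silylation is much faster at the phenols than at the hindered benzhydrol hydroxyl, and silylation of the carbinol would be harmless because that oxygen leaves in step 7.

Step 6
Reactants: 8 1-(benzyloxy)-4-ethynylbenzene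
Product: 11 potassium {[4-(benzyloxy)phenyl]ethynyl}trifluoroborate, via lithium acetylide 9 (not isolated), via lithium alkynyltrimethoxyborate 10 (not isolated)
Conditions: n-BuLi, THF, −78 °C; B(OMe)3, −78 → −20 °C; aq. KHF2
Reagents that add atoms: n-butyllithium, [Li]CCCC; trimethyl borate, COB(OC)OC; potassium hydrogen difluoride, [K+].[F-].F
Why: Deprotonation of the terminal alkyne, borylation and fluoride exchange is the standard preparation of potassium alkynyltrifluoroborates.

Step 7
Reactants: 7 bis[3-(benzyloxy)-2-(tert-butyldimethylsilyloxy)-4-(methoxymethoxy)phenyl]methanol; 11 potassium {[4-(benzyloxy)phenyl]ethynyl}trifluoroborate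
Product: 12 3,3-bis[3-(benzyloxy)-2-(tert-butyldimethylsilyloxy)-4-(methoxymethoxy)phenyl]-1-[4-(benzyloxy)phenyl]prop-1-yne
Conditions: BF3·OEt2 (1.2 equiv), MeCN/CH2Cl2, −40 → −10 °C, short contact
Reagents that add atoms: none
Why: Lewis-acid-mediated SN1 substitution of a benzhydrol by an alkynyltrifluoroborate: the benzhydryl cation, stabilised by four ortho/para oxygens, forms at low temperature, where the MOM and silyl ethers should survive, and accepts the alkynyl group.

Step 8
Reactants: 12 3,3-bis[3-(benzyloxy)-2-(tert-butyldimethylsilyloxy)-4-(methoxymethoxy)phenyl]-1-[4-(benzyloxy)phenyl]prop-1-yne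
Product: 13 (Z)-3,3-bis[3-(benzyloxy)-2-(tert-butyldimethylsilyloxy)-4-(methoxymethoxy)phenyl]-1-[4-(benzyloxy)phenyl]prop-1-ene
Conditions: H2 (1 atm), Pd/CaCO3 poisoned with Pb(OAc)2, quinoline, EtOAc, rt, stopped at 1 equiv H2
Reagents that add atoms: none
Why: Lindlar semihydrogenation adds hydrogen syn and stops at the Z-alkene; the poisoned catalyst does not cleave benzyl ethers.

Step 9
Reactants: 13 (Z)-3,3-bis[3-(benzyloxy)-2-(tert-butyldimethylsilyloxy)-4-(methoxymethoxy)phenyl]-1-[4-(benzyloxy)phenyl]prop-1-ene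
Product: 14 (2S,3R)-2-[4-(benzyloxy)phenyl]-3-{bis[3-(benzyloxy)-2-(tert-butyldimethylsilyloxy)-4-(methoxymethoxy)phenyl]methyl}oxirane (cis)
Conditions: (S,S)-N,N'-bis(3,5-di-tert-butylsalicylidene)-1,2-cyclohexanediaminomanganese chloride (8 mol%), NMO (5 equiv), m-CPBA (2 equiv), CH2Cl2, −78 °C; Et3N-deactivated silica
Reagents that add atoms: 3-chloroperoxybenzoic acid, OOC(=O)c1cccc(Cl)c1
Why: Jacobsen–Katsuki epoxidation of a cis-disubstituted aryl alkene: the (S,S)-catalyst should give S at the aryl-bearing carbon (as with cis-β-methylstyrene, indene and cis-cinnamates), hence the (2S,3R)-cis-epoxide, and the anhydrous low-temperature protocol with buffering NMO limits cis-to-trans leakage and spares the silyl ethers.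

Step 10
Reactants: 14 (2S,3R)-2-[4-(benzyloxy)phenyl]-3-{bis[3-(benzyloxy)-2-(tert-butyldimethylsilyloxy)-4-(methoxymethoxy)phenyl]methyl}oxirane
Product: 15 (2S,3R)-2-[4-(benzyloxy)phenyl]-3-{bis[3-(benzyloxy)-2-hydroxy-4-(methoxymethoxy)phenyl]methyl}oxirane (cis)
Conditions: Bu4NF (2.2 equiv), AcOH (2.2 equiv), THF, −20 °C; cold neutral work-up, used at once
Reagents that add atoms: none
Why: Fluoride cleavage of aryl silyl ethers; the AcOH buffer keeps the phenols protonated so that no phenoxide opens the epoxide in the 5-exo mode.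

Step 11
Reactants: 15 (2S,3R)-2-[4-(benzyloxy)phenyl]-3-{bis[3-(benzyloxy)-2-hydroxy-4-(methoxymethoxy)phenyl]methyl}oxirane
Product: 16 (2R,3R,4S)-8-(benzyloxy)-4-[3-(benzyloxy)-2-hydroxy-4-(methoxymethoxy)phenyl]-2-[4-(benzyloxy)phenyl]-7-(methoxymethoxy)chroman-3-ol (2,3-cis-3,4-trans)
Conditions: PPTS (10 mol%), CH2Cl2, −20 → 0 °C
Reagents that add atoms: none
Why: Proposed new method: PPTS hydrogen-bonds to the epoxide oxygen and one ortho-phenol attacks the benzylic carbon C2U from the back (6-endo-tet closure of upper ring C, preferred over 5-exo attack at C3U because the 4-benzyloxyphenyl group weakens the C2U–O bond), so C2U is inverted (2S to 2R), the epoxide oxygen stays on C3U with retention, and the cis-epoxide gives the 2,3-cis ring. The closest known reactions are the acid-mediated 6-endo cyclisations of 2-hydroxyaryl-substituted aryl epoxides to flavan-3-ols and diastereotopic-group-selective cyclisations of bis-aryl methanes; their combination on this substrate class is untested. C4U becomes stereogenic through the choice of aryl group, and this choice is controlled by the two epoxide stereocentres: backside attack on a cis-epoxide allows only the half-chair in which the C2U aryl is pseudo-axial and the C3U oxygen pseudo-equatorial, and a pseudo-axial spectator aryl at C4U would clash 1,3-syn with the C2U aryl, so the aryl that cyclises should be the one that leaves the spectator pseudo-equatorial, trans to both neighbours (3,4-trans, 2R,3R,4S). Three selectivities are needed: ring size, secured by benzylic activation; inversion instead of ionisation, secured by weak acid, low temperature, a non-nucleophilic solvent and the inductive effect of the C3U oxygen; and the diastereotopic-group choice, for which only the conformational argument stands against the peri strain with H5U, and this is the point at risk. The spectator ring emerges with a single free phenol (C7L), which is used in step 12.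

Step 12
Reactants: 16 (2R,3R,4S)-8-(benzyloxy)-4-[3-(benzyloxy)-2-hydroxy-4-(methoxymethoxy)phenyl]-2-[4-(benzyloxy)phenyl]-7-(methoxymethoxy)chroman-3-ol
Product: 17 (2R,3R,4S)-8-(benzyloxy)-4-[3-(benzyloxy)-5-bromo-2-hydroxy-4-(methoxymethoxy)phenyl]-2-[4-(benzyloxy)phenyl]-7-(methoxymethoxy)chroman-3-ol
Conditions: NBS (1.0 equiv), CH2Cl2, −78 °C
Reagents that add atoms: N-bromosuccinimide, O=C1CCC(=O)N1Br
Why: Electrophilic aromatic bromination: the only free phenol (C7L) has both ortho positions substituted, so bromine should enter para, at C4aL, far faster than at any position of the fully etherified rings.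

Step 13
Reactants: 17 (2R,3R,4S)-8-(benzyloxy)-4-[3-(benzyloxy)-5-bromo-2-hydroxy-4-(methoxymethoxy)phenyl]-2-[4-(benzyloxy)phenyl]-7-(methoxymethoxy)chroman-3-ol
Product: 18 (2R,3R,4R)-3,8-bis(benzyloxy)-4-[2,3-bis(benzyloxy)-5-bromo-4-(methoxymethoxy)phenyl]-2-[4-(benzyloxy)phenyl]-7-(methoxymethoxy)chromane (same spatial arrangement as 17; the C4 label changes only through CIP priorities)
Conditions: NaH, BnBr, Bu4NI (cat.), DMF, 0 °C → rt
Reagents that add atoms: benzyl bromide, BrCc1ccccc1
Why: Williamson benzylation of the C7L phenol and the C3U alcohol; no base-sensitive group is present and no stereocentre is touched.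

Step 14
Reactants: 19 (benzyloxy)acetyl chloride; 20 ethanethiol
Product: 21 S-ethyl 2-(benzyloxy)ethanethioate
Conditions: Et3N, CH2Cl2, 0 °C
Reagents that add atoms: none
Why: Acylation of a thiol by an acid chloride (thioester formation).

Step 15
Reactants: 21 S-ethyl 2-(benzyloxy)ethanethioate
Product: 23 (Z)-{[2-(benzyloxy)-1-(ethylsulfanyl)ethenyl]oxy}trimethylsilane, via lithium enolate 22 (not isolated)
Conditions: LiN(i-Pr)2, THF, −78 °C; Me3SiCl
Reagents that add atoms: lithium diisopropylamide, [Li]N(C(C)C)C(C)C; chlorotrimethylsilane, C[Si](C)(C)Cl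
Why: Kinetic enolisation and O-silylation give the ketene silyl thioacetal used in tin-promoted glycolate aldol reactions.

Step 16
Reactants: 23 (Z)-{[2-(benzyloxy)-1-(ethylsulfanyl)ethenyl]oxy}trimethylsilane; 24 4-(benzyloxy)benzaldehyde
Product: 25 S-ethyl (2S,3S)-2-(benzyloxy)-3-[4-(benzyloxy)phenyl]-3-hydroxypropanethioate (anti)
Conditions: Sn(OTf)2, (R)-1-methyl-2-[(naphthalen-1-ylamino)methyl]pyrrolidine, Bu2Sn(OAc)2, CH2Cl2, −78 °C; aq. NaHCO3
Reagents that add atoms: none
Why: Asymmetric Mukaiyama aldol reaction: α-benzyloxy ketene silyl thioacetals add to aromatic aldehydes through a tin-coordinated open transition state to give anti adducts, and the chiral diamine on tin sets the absolute configuration of both new centres (2S,3S, see the remark above).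

Step 17
Reactants: 25 S-ethyl (2S,3S)-2-(benzyloxy)-3-[4-(benzyloxy)phenyl]-3-hydroxypropanethioate
Product: 26 S-ethyl (2S,3S)-2-(benzyloxy)-3-[4-(benzyloxy)phenyl]-3-(methoxymethoxy)propanethioate
Conditions: MOMCl, i-Pr2NEt, CH2Cl2, 0 °C → rt
Reagents that add atoms: chloromethyl methyl ether, COCCl
Why: MOM ether formation at the benzylic alcohol under non-acidic conditions; no stereocentre is touched.

Step 18
Reactants: 26 S-ethyl (2S,3S)-2-(benzyloxy)-3-[4-(benzyloxy)phenyl]-3-(methoxymethoxy)propanethioate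
Product: 27 (2S,3S)-2-(benzyloxy)-3-[4-(benzyloxy)phenyl]-3-(methoxymethoxy)propanal
Conditions: i-Bu2AlH, CH2Cl2, −78 °C; aq. KNaC4H4O6; used without storage
Reagents that add atoms: none
Why: Partial reduction of a thioester stops at the aldehyde because the tetrahedral aluminium intermediate survives until work-up; immediate use avoids α-epimerisation.

Step 19
Reactants: 18 (2R,3R,4R)-3,8-bis(benzyloxy)-4-[2,3-bis(benzyloxy)-5-bromo-4-(methoxymethoxy)phenyl]-2-[4-(benzyloxy)phenyl]-7-(methoxymethoxy)chromane; 27 (2S,3S)-2-(benzyloxy)-3-[4-(benzyloxy)phenyl]-3-(methoxymethoxy)propanal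
Product: 30 compound 18 with Br replaced by a (1S,2R,3S)-2-(benzyloxy)-3-[4-(benzyloxy)phenyl]-1-hydroxy-3-(methoxymethoxy)propyl group (C4L S; C3L R; C2L S; 3,4-syn-2,3-anti), via aryllithium 28 (not isolated), via arylmagnesium bromide 29 (not isolated)
Conditions: n-BuLi, Et2O/THF, −78 °C; MgBr2·OEt2, −78 → −20 °C; 27 (1.5 equiv), CH2Cl2, −78 °C; aq. NH4Cl
Reagents that add atoms: n-butyllithium, [Li]CCCC; magnesium bromide, Br[Mg]Br
Why: Bromine–lithium exchange ortho to the MOM ether, transmetalation and Cram-chelate-controlled Grignard addition: magnesium bridges the carbonyl and α-benzyloxy oxygens and the aryl group adds anti to the C2L-bearing chain, which should give the 3,4-syn carbinol (the later 3,4-trans ring relationship); chelation through the β-MOM oxygen predicts the same isomer.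

Step 20
Reactants: 30 C4L carbinol
Product: 31 C4L benzyl ether of 30 (chain (1S,2R,3S)-1,2-bis(benzyloxy)-3-[4-(benzyloxy)phenyl]-3-(methoxymethoxy)propyl)
Conditions: NaH, BnBr, Bu4NI (cat.), THF/DMF, 0 °C → rt
Reagents that add atoms: benzyl bromide, BrCc1ccccc1
Why: Williamson benzylation caps the ionisable C4L hydroxyl so that the later Mitsunobu activation can take place only at C2L.

Step 21
Reactants: 31 C4L benzyl ether
Product: 33 triol with free C7U phenol and free C8aL phenol and free C2L alcohol (chain (1S,2S,3S)-1,2-bis(benzyloxy)-3-[4-(benzyloxy)phenyl]-3-hydroxypropyl; same spatial arrangement as 31), via bis(trimethylsilyl) ether bipyridinium triflate 32 (not isolated)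
Conditions: Me3SiOTf, 2,2'-bipyridyl, CH2Cl2, 0 °C → rt; then H2O
Reagents that add atoms: trimethylsilyl trifluoromethanesulfonate, C[Si](C)(C)OS(=O)(=O)C(F)(F)F; 2,2'-bipyridyl, c1ccc(-c2ccccn2)nc1
Why: Silyl triflate/bipyridyl cleavage of MOM ethers (aryl MOM to aryl silyl ether, alkyl MOM to a bipyridinium acetal, both hydrolysed by water) runs under nearly neutral conditions, so the ionisable C4L benzyl ether and the C4U–C6L bond should be spared while all three hydroxyls are released in one operation.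

Step 22
Reactants: 33 triol
Product: 34 octabenzyl ether of the target with free C7U phenol: lower ring C closed, 2,3-cis-3,4-trans (lower unit 2R,3R,4S)
Conditions: PPh3, DIAD, THF (0.005 M), 0 °C → rt
Reagents that add atoms: none
Why: Intramolecular Mitsunobu etherification (6-exo-tet): the C8aL phenol displaces the activated C2L alcohol with inversion, turning the 2,3-anti chain into the 2,3-cis ring; high dilution keeps the C7U phenol from reacting intermolecularly and the β-benzyloxy group disfavours ionisation at C2L.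

Step 23
Reactants: 34 octabenzyl ether
Product: 35 (2R,3R,4S)-2-(4-hydroxyphenyl)-6-[(2R,3R,4S)-3,7,8-trihydroxy-2-(4-hydroxyphenyl)chroman-4-yl]chromane-3,4,7,8-tetrol (target)
Conditions: H2 (1 atm), Pd(OH)2/C, THF/MeOH, rt, stopped when debenzylation is complete; argon work-up
Reagents that add atoms: none
Why: Hydrogenolysis of the eight benzyl ethers under neutral conditions, as in the last step of proanthocyanidin syntheses; the unhindered PhCH2–O bond of the C4L ether should cleave before the ring C4L–O bond, and short neutral exposure protects the benzylic C4L hydroxyl.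

Compound list
1 | pyrogallol | Oc1cccc(O)c1O | starting material
2 | 2,3,4-trihydroxybenzoic acid | OC(=O)c1ccc(O)c(O)c1O | starting material
3 | bis(2,3,4-trihydroxyphenyl)methanone | O=C(c1ccc(O)c(O)c1O)c1ccc(O)c(O)c1O | intermediate
4 | bis[2,3-dihydroxy-4-(methoxymethoxy)phenyl]methanone | O=C(c1ccc(OCOC)c(O)c1O)c1ccc(OCOC)c(O)c1O | intermediate
5 | bis[3-(benzyloxy)-2-hydroxy-4-(methoxymethoxy)phenyl]methanone | O=C(c1ccc(OCOC)c(OCc2ccccc2)c1O)c1ccc(OCOC)c(OCc2ccccc2)c1O | intermediate
6 | bis[3-(benzyloxy)-2-hydroxy-4-(methoxymethoxy)phenyl]methanol | OC(c1ccc(OCOC)c(OCc2ccccc2)c1O)c1ccc(OCOC)c(OCc2ccccc2)c1O | intermediate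
7 | bis[3-(benzyloxy)-2-(tert-butyldimethylsilyloxy)-4-(methoxymethoxy)phenyl]methanol | OC(c1ccc(OCOC)c(OCc2ccccc2)c1O[Si](C)(C)C(C)(C)C)c1ccc(OCOC)c(OCc2ccccc2)c1O[Si](C)(C)C(C)(C)C | intermediate
8 | 1-(benzyloxy)-4-ethynylbenzene | C#Cc1ccc(OCc2ccccc2)cc1 | starting material
9 | lithium [4-(benzyloxy)phenyl]acetylide | [Li]C#Cc1ccc(OCc2ccccc2)cc1 | intermediate
10 | lithium {[4-(benzyloxy)phenyl]ethynyl}trimethoxyborate | [Li+].CO[B-](OC)(OC)C#Cc1ccc(OCc2ccccc2)cc1 | intermediate
11 | potassium {[4-(benzyloxy)phenyl]ethynyl}trifluoroborate | [K+].F[B-](F)(F)C#Cc1ccc(OCc2ccccc2)cc1 | intermediate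
12 | 3,3-bis[3-(benzyloxy)-2-(tert-butyldimethylsilyloxy)-4-(methoxymethoxy)phenyl]-1-[4-(benzyloxy)phenyl]prop-1-yne | C(c1ccccc1)Oc1ccc(C#CC(c2ccc(OCOC)c(OCc3ccccc3)c2O[Si](C)(C)C(C)(C)C)c2ccc(OCOC)c(OCc3ccccc3)c2O[Si](C)(C)C(C)(C)C)cc1 | intermediate
13 | (Z)-3,3-bis[3-(benzyloxy)-2-(tert-butyldimethylsilyloxy)-4-(methoxymethoxy)phenyl]-1-[4-(benzyloxy)phenyl]prop-1-ene | C(c1ccccc1)Oc1ccc(/C=C\C(c2ccc(OCOC)c(OCc3ccccc3)c2O[Si](C)(C)C(C)(C)C)c2ccc(OCOC)c(OCc3ccccc3)c2O[Si](C)(C)C(C)(C)C)cc1 | intermediate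
14 | (2S,3R)-2-[4-(benzyloxy)phenyl]-3-{bis[3-(benzyloxy)-2-(tert-butyldimethylsilyloxy)-4-(methoxymethoxy)phenyl]methyl}oxirane | C(c1ccccc1)Oc1ccc([C@@H]2O[C@@H]2C(c2ccc(OCOC)c(OCc3ccccc3)c2O[Si](C)(C)C(C)(C)C)c2ccc(OCOC)c(OCc3ccccc3)c2O[Si](C)(C)C(C)(C)C)cc1 | intermediate
15 | (2S,3R)-2-[4-(benzyloxy)phenyl]-3-{bis[3-(benzyloxy)-2-hydroxy-4-(methoxymethoxy)phenyl]methyl}oxirane | C(c1ccccc1)Oc1ccc([C@@H]2O[C@@H]2C(c2ccc(OCOC)c(OCc3ccccc3)c2O)c2ccc(OCOC)c(OCc3ccccc3)c2O)cc1 | intermediate
16 | (2R,3R,4S)-8-(benzyloxy)-4-[3-(benzyloxy)-2-hydroxy-4-(methoxymethoxy)phenyl]-2-[4-(benzyloxy)phenyl]-7-(methoxymethoxy)chroman-3-ol | C(c1ccccc1)Oc1ccc([C@H]2Oc3c(ccc(OCOC)c3OCc3ccccc3)[C@H](c3ccc(OCOC)c(OCc4ccccc4)c3O)[C@H]2O)cc1 | intermediate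
17 | (2R,3R,4S)-8-(benzyloxy)-4-[3-(benzyloxy)-5-bromo-2-hydroxy-4-(methoxymethoxy)phenyl]-2-[4-(benzyloxy)phenyl]-7-(methoxymethoxy)chroman-3-ol | C(c1ccccc1)Oc1ccc([C@H]2Oc3c(ccc(OCOC)c3OCc3ccccc3)[C@H](c3cc(Br)c(OCOC)c(OCc4ccccc4)c3O)[C@H]2O)cc1 | intermediate
18 | (2R,3R,4R)-3,8-bis(benzyloxy)-4-[2,3-bis(benzyloxy)-5-bromo-4-(methoxymethoxy)phenyl]-2-[4-(benzyloxy)phenyl]-7-(methoxymethoxy)chromane | C(c1ccccc1)Oc1ccc([C@H]2Oc3c(ccc(OCOC)c3OCc3ccccc3)[C@H](c3cc(Br)c(OCOC)c(OCc4ccccc4)c3OCc3ccccc3)[C@H]2OCc2ccccc2)cc1 | intermediate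
19 | (benzyloxy)acetyl chloride | O=C(Cl)COCc1ccccc1 | starting material
20 | ethanethiol | CCS | starting material
21 | S-ethyl 2-(benzyloxy)ethanethioate | CCSC(=O)COCc1ccccc1 | intermediate
22 | lithium (Z)-2-(benzyloxy)-1-(ethylsulfanyl)ethenolate | CCS/C(O[Li])=C\OCc1ccccc1 | intermediate
23 | (Z)-{[2-(benzyloxy)-1-(ethylsulfanyl)ethenyl]oxy}trimethylsilane | CCS/C(O[Si](C)(C)C)=C\OCc1ccccc1 | intermediate
24 | 4-(benzyloxy)benzaldehyde | O=Cc1ccc(OCc2ccccc2)cc1 | starting material
25 | S-ethyl (2S,3S)-2-(benzyloxy)-3-[4-(benzyloxy)phenyl]-3-hydroxypropanethioate | O[C@@H](c1ccc(OCc2ccccc2)cc1)[C@H](OCc1ccccc1)C(=O)SCC | intermediate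
26 | S-ethyl (2S,3S)-2-(benzyloxy)-3-[4-(benzyloxy)phenyl]-3-(methoxymethoxy)propanethioate | COCO[C@@H](c1ccc(OCc2ccccc2)cc1)[C@H](OCc1ccccc1)C(=O)SCC | intermediate
27 | (2S,3S)-2-(benzyloxy)-3-[4-(benzyloxy)phenyl]-3-(methoxymethoxy)propanal | COCO[C@@H](c1ccc(OCc2ccccc2)cc1)[C@H](OCc1ccccc1)C=O | intermediate
28 | aryllithium from 18 (Li at C4aL) | C(c1ccccc1)Oc1ccc([C@H]2Oc3c(ccc(OCOC)c3OCc3ccccc3)[C@H](c3cc([Li])c(OCOC)c(OCc4ccccc4)c3OCc3ccccc3)[C@H]2OCc2ccccc2)cc1 | intermediate
29 | arylmagnesium bromide from 18 (MgBr at C4aL) | C(c1ccccc1)Oc1ccc([C@H]2Oc3c(ccc(OCOC)c3OCc3ccccc3)[C@H](c3cc([Mg]Br)c(OCOC)c(OCc4ccccc4)c3OCc3ccccc3)[C@H]2OCc2ccccc2)cc1 | intermediate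
30 | C4L carbinol: 18 with Br replaced by the (1S,2R,3S)-2-(benzyloxy)-3-[4-(benzyloxy)phenyl]-1-hydroxy-3-(methoxymethoxy)propyl group | C(c1ccccc1)Oc1ccc([C@H]2Oc3c(ccc(OCOC)c3OCc3ccccc3)[C@H](c3cc([C@H](O)[C@@H](OCc4ccccc4)[C@@H](OCOC)c4ccc(OCc5ccccc5)cc4)c(OCOC)c(OCc4ccccc4)c3OCc3ccccc3)[C@H]2OCc2ccccc2)cc1 | intermediate
31 | C4L benzyl ether of 30 | C(c1ccccc1)Oc1ccc([C@H]2Oc3c(ccc(OCOC)c3OCc3ccccc3)[C@H](c3cc([C@H](OCc4ccccc4)[C@@H](OCc4ccccc4)[C@@H](OCOC)c4ccc(OCc5ccccc5)cc4)c(OCOC)c(OCc4ccccc4)c3OCc3ccccc3)[C@H]2OCc2ccccc2)cc1 | intermediate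
32 | 31 with both aryl MOM groups replaced by trimethylsilyl and the C2L MOM group replaced by a (2,2'-bipyridin-1-ium-1-yl)methyl group, triflate salt | C(c1ccccc1)Oc1ccc([C@H]2Oc3c(ccc(O[Si](C)(C)C)c3OCc3ccccc3)[C@H](c3cc([C@H](OCc4ccccc4)[C@@H](OCc4ccccc4)[C@@H](OC[n+]4ccccc4-c4ccccn4)c4ccc(OCc5ccccc5)cc4)c(O[Si](C)(C)C)c(OCc4ccccc4)c3OCc3ccccc3)[C@H]2OCc2ccccc2)cc1.[O-]S(=O)(=O)C(F)(F)F | intermediate
33 | triol: 31 with free C7U phenol, free C8aL phenol and free C2L alcohol | C(c1ccccc1)Oc1ccc([C@H]2Oc3c(ccc(O)c3OCc3ccccc3)[C@H](c3cc([C@H](OCc4ccccc4)[C@@H](OCc4ccccc4)[C@@H](O)c4ccc(OCc5ccccc5)cc4)c(O)c(OCc4ccccc4)c3OCc3ccccc3)[C@H]2OCc2ccccc2)cc1 | intermediate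
34 | octabenzyl ether of the target (free C7U phenol; benzyl on 4'U, 8U, 3U, 7L, 8L, 4'L, 3L and 4L oxygens) | C(c1ccccc1)Oc1ccc([C@H]2Oc3c(ccc(O)c3OCc3ccccc3)[C@H](c3cc4c(c(OCc5ccccc5)c3OCc3ccccc3)O[C@H](c3ccc(OCc5ccccc5)cc3)[C@H](OCc3ccccc3)[C@H]4OCc3ccccc3)[C@H]2OCc2ccccc2)cc1 | intermediate
35 | (2R,3R,4S)-2-(4-hydroxyphenyl)-6-[(2R,3R,4S)-3,7,8-trihydroxy-2-(4-hydroxyphenyl)chroman-4-yl]chromane-3,4,7,8-tetrol | Oc1ccc([C@H]2Oc3c(ccc(O)c3O)[C@H](c3cc4c(c(O)c3O)O[C@H](c3ccc(O)cc3)[C@H](O)[C@H]4O)[C@H]2O)cc1 | target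

Total step count: 23. Longest linear sequence: 17 steps (steps 1–5, 7–13, 19–23).

Steps most likely to fail

1. Step 11 (Proposed new method). What may go wrong: the two diastereotopic aryl groups are not told apart, so both C4U epimers form, or partial ionisation at C2U erodes the 2,3-cis relationship. The fallback replaces kinetic group selection by separation of pre-formed C4 diastereomers and uses only known reactions. It sets out from 14. One equivalent of Bu4NF/AcOH removes a single silyl group; the two monophenols are diastereomers at the methine carbon and are separated by chromatography. The isomer with the free phenol on the future upper ring A, the monosilyl monophenol epoxide F1, is cyclised with PPTS in CH2Cl2; this is an ordinary 6-endo phenol–epoxide closure with only one phenol available, so C4U is fixed beforehand, and it gives the C7L-silylated 4-arylflavan-3-ol F2. Bu4NF then releases the C7L phenol and the route is rejoined at 16. The other monophenol is re-silylated (TBSCl, imidazole) to 14 and recycled. Which monophenol is which would be assigned by NOE analysis after cyclisation.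

2. Step 9. What may go wrong: weak facial discrimination and cis-to-trans leakage in the stepwise metal-oxo oxygen transfer, made worse by the bulky diarylmethyl substituent. The fallback sets out from 13 and uses a concerted dioxirane oxygen transfer (Shi epoxidation for cis-olefins), which cannot scramble the alkene geometry: the glucose-derived oxazolidinone ketone of the enantiomeric series that delivers the (2S,3R)-epoxide, KHSO5 (as 2KHSO5·KHSO4·K2SO4), K2CO3/AcOH buffer at pH 8, dimethoxyethane/dimethoxymethane, −10 °C. It comes back to the route at 14 and makes no new compound, F0.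

3. Step 19. What may go wrong: incomplete chelation control giving both C4L epimers, or enolisation of aldehyde 27 by the hindered aryl nucleophile. The fallback moves the stereochemical decision from aryl addition to hydride delivery. It sets out from 30 obtained as an epimer mixture at C4L; Dess–Martin oxidation gives the aryl ketone F3, and reduction with LiBH(s-Bu)3 in THF at −78 °C under Felkin–Anh control (hydride anti to the α-benzyloxy group) should give the 3,4-syn alcohol, so the route is rejoined at 30.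

Further compounds
F1 | step 11 | (2S,3R)-2-[4-(benzyloxy)phenyl]-3-{[3-(benzyloxy)-2-hydroxy-4-(methoxymethoxy)phenyl][3-(benzyloxy)-2-(tert-butyldimethylsilyloxy)-4-(methoxymethoxy)phenyl]methyl}oxirane, methine diastereomer that leads to the C4U configuration of 16 | C(c1ccccc1)Oc1ccc([C@@H]2O[C@@H]2[C@H](c2ccc(OCOC)c(OCc3ccccc3)c2O)c2ccc(OCOC)c(OCc3ccccc3)c2O[Si](C)(C)C(C)(C)C)cc1
F2 | step 11 | compound 16 carrying a tert-butyldimethylsilyl ether on the C7L oxygen | C(c1ccccc1)Oc1ccc([C@H]2Oc3c(ccc(OCOC)c3OCc3ccccc3)[C@H](c3ccc(OCOC)c(OCc4ccccc4)c3O[Si](C)(C)C(C)(C)C)[C@H]2O)cc1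
F0 | step 9 | none | none
F3 | step 19 | aryl ketone: compound 30 with C4L oxidised to the carbonyl | C(c1ccccc1)Oc1ccc([C@H]2Oc3c(ccc(OCOC)c3OCc3ccccc3)[C@H](c3cc(C(=O)[C@@H](OCc4ccccc4)[C@@H](OCOC)c4ccc(OCc5ccccc5)cc4)c(OCOC)c(OCc4ccccc4)c3OCc3ccccc3)[C@H]2OCc2ccccc2)cc1
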